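## Structural features

Kazinol K is an achiral 1,3-diarylpropane: a saturated three-carbon chain joins C1 of ring A to C6 of a 2,2-dimethyl-2H-chromene (ring B with its fused pyran ring). Ring A is a resorcinol with hydroxyls at C2 and C4 (counted from the chain carbon) and a 2-methylbut-3-en-2-yl group at C5, so a quaternary benzylic carbon sits ortho to the C4 hydroxyl. Ring B is pentasubstituted: the chain at C6, a 3-methylbut-2-enyl (prenyl) group at C5, the pyran carbon C4 on C4a, the pyran oxygen on C8a and a free hydroxyl at C8; only C7 carries hydrogen. The target has no stereocentre, so no configurations stand next to each other; the only stereocentre of the route is transient. The fragile parts are the electron-rich chromene double bond with its tertiary allylic C–O bond, the prenyl alkene, the terminal alkene next to a phenol (acid closes it to a dihydrobenzofuran) and three oxidisable phenols. Four C=C bonds exclude catalytic hydrogenation and dissolving metals once they are in place. The real difficulty is regiochemistry on two crowded arenes (C5 against C3 on ring A, five different substituents on ring B) and joining them through a saturated chain without a reduction that touches the alkenes. The key step uses the fact that O2 of ring A is ortho to the chain: C1, C2 and O2 of ring A with the three chain carbons are the six atoms of a chroman ring, and the O–C2 bond of that 2-arylchroman is benzylic to ring B and para to the pyran oxygen, so it can be cut again by ionisation and hydride transfer.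

## Logic of the disconnections

**24 ⇒ 22.** The O–C(carbonate) bond on ring A and the O–Si bond on ring B are cut. Both phenols must be masked while a Grignard base and a Lewis acid are in use. The forward step must be free of acid, because the chromene, both C5 alkenes and the ortho-allyl phenol do not tolerate it; fluoride and mild base meet this.

**22 ⇒ 21.** The ring A oxygen is reconnected to chain C3, so the forward step cuts that benzylic C–O bond. The open chain becomes a 2-arylchroman whose two ring bonds can be made at once. The forward step must cleave only this C–O bond and deliver hydride faster than the neighbouring prenyl alkene can capture the cation. The stereocentre of 21 disappears here, so it needs no control.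

**21 ⇒ 8 + 18 (through 20).** Chain C1–C2 and the O–C3 bond are cut, the retron of an oxadiene–alkene [4+2] cycloaddition. The molecule falls into two arenes of similar size, each already carrying its C5 unit, and no chain-building steps are needed. The heterodiene 20 must be generated at low temperature without acid, the vinyl group of 18 must outrun the other alkenes, and the polarity of the addition must give the 2-aryl isomer.

**18 ⇒ 17.** The terminal C=C bond is cut to a formyl group, which also activates the ring for the preceding coupling.

**17 ⇒ 15 + 16.** The bond from ring C5 to the prenyl CH2 is cut. A halogen fixes the position, and the prenyl group enters after the thermal chromene step. The coupling must transfer the prenyl group through its primary carbon at a bromide flanked by two substituents.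

**15 ⇒ 13 (through 14).** The chromene C4–C4a bond is cut; the O1–C2 bond is broken and remade in the cascade. The pyran ring then comes from a simple aryl propargyl ether. The only free ortho position must accept the [3,3] shift, and the aldehyde, bromide and silyl ether must survive heat.

**13 ⇒ 12 ⇒ 10 + 11, and 10 ⇒ 9.** The O–Si bond, the O4–C(tertiary) ether bond and finally two O–CH3 bonds are cut, back to a commercial bromo-dimethoxy aldehyde. The demand is on the etherification: it must take the hydroxyl para to the formyl group and leave its neighbour for silylation.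

**8 ⇒ 7 ⇒ 6.** One C–H bond of the CH2OH group is cut (aldehyde reduction), then two O–C(carbonate) bonds. The ortho carbonate is the trigger that 20 needs; the para carbonate is a spectator that lowers the nucleophilicity of ring A later. The reduction must not free an alkoxide warm enough to take over the neighbouring carbonate.

**6 ⇒ 3 (through 4 and 5) ⇒ 1 + 2.** The bond from ring C5 to the quaternary carbon is cut (aromatic Claisen retron), then the O4–CH2 bond. The quaternary carbon and the terminal alkene arise from a plain prenyl ether. The shift must go to C5. A free, hydrogen-bonded 2-hydroxyl is expected to steer it to C3, between the two oxygens, so that hydroxyl is silylated in the flask before heating.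

## Other disconnections considered

**Alternative 1:** The cut is at the benzylic CH2–CH= bonds of both C5 units on ring B (the future chromene C4–C3 bond and the prenyl C1–C2 bond).

- **Forward step.** Excess alkenyl Grignard reagent A3 removes the two acetates of diacetate bis(pivalate) A2. Each phenoxide expels the pivalate on the CH2 group ortho or para to it, and A3 adds to the resulting ortho- and para-quinone methides to give catechol A1, whose prenyl groups sit at C3 and C4 of the benzene-1,2-diol.
- **In favour.** Two C–C bonds and both C5 units form in one operation by carbanion addition, which is faster and less sensitive to hindrance than a cycloaddition; on this point it is the better of the two. The chain is already present in A2, so no benzylic C–O bond has to be cut next to a prenyl group; this is also better than the chosen plan.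
- **Against.** A2 needs a fully substituted ring B with two adjacent acyloxymethyl groups beside a catechol. A1 is a free, oxidation-prone catechol that must be closed oxidatively to the chromene at one oxygen only. The methoxymethyl ethers on ring A must come off with acid when the chromene, the prenyl group and the ortho-allyl phenol are all present.
- **Comparison.** Both plans generate quinone methides by acyl transfer and elimination under Grignard conditions, and they are equal in mechanistic precedent. The alternative closes no ring, so the pyran ring and an acidic deprotection remain. The saving in the key step is spent on making A2 and on a less secure endgame.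

**Alternative 2:** The cut is in ring B itself, at C7–C8, C5–C6 and C8–C8a.

- **Forward step.** Irradiation of diazo ketone A5 gives a vinylketene by Wolff rearrangement. It adds siloxyalkyne A6 in a [2+2] reaction; 4π opening, 6π closure and tautomerisation on heating give chromanol A4.
- **In favour.** The substitution pattern of ring B is set without ambiguity, and the pyran oxygen and the C8 hydroxyl come out differentiated. That is better than the selective etherification of a catechol in step 6.
- **Against.** A4 is a chroman, so the C3–C4 double bond must be introduced later by dehydrogenation beside a prenyl group. C6 carries oxygen where the target has carbon, so a triflate and an sp2–sp3 coupling are needed to attach the chain. The diazo carbon of A5 carries a prenyl group, which invites cyclopropanation of its alkene and 1,2-hydride shift in competition with the Wolff rearrangement.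
- **Comparison.** The pericyclic cascade is neutral and regiochemically the equal of the chosen route or better. It builds ring B from scratch where the chosen route starts from a commercial arene with both oxygens and the formyl carbon in place. Ring B alone would take more steps than steps 5 to 10 and would still lack the chain and the chromene double bond.

**Alternative 3:** The cut is in ring A, at C1–C6 and C3–C4.

- **Forward step.** A hindered alkoxide base adds the more substituted enolate of methyl ketone A8 to acrylate A9 (Michael addition). The methyl enolate then attacks the ester (Claisen condensation) and closes dione A7 as a mixture of diastereomers, which must then be dehydrogenated to the resorcinol.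
- **In favour.** The 2-methylbut-3-en-2-yl group arrives with A9, so its position on ring A is fixed by the annulation and does not depend on the direction of a Claisen shift; that is better than step 2. The chain is already in A8, and the annulation needs no transition metal.
- **Against.** The Michael addition must go through the internal enolate although the methyl side is the easier one to deprotonate. A9 is a twisted, weakly activated acceptor next to a quaternary carbon. The weakest point is the aromatisation of A7: the halogenating or dehydrogenating agents used for it would also meet four alkenes and an electron-rich chromene. The methoxymethyl ether on ring B again needs acid.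
- **Comparison.** The stereocentres of A7 are irrelevant, as is the one in 21; on that point the plans are equal. Ring B needs the same chromene and prenyl chemistry as the chosen route plus a five-carbon ketone chain, so the total is longer and the oxidation state change at the end is riskier than the hydride opening of 21.

Key step: step 11

Remark on the chemistry: 21 is made and used as the racemate, since its only stereocentre becomes a CH2 group in step 12 and 24 has none; 8 is the cheaper partner and is used in excess in step 11.

## Route

**Step 1**
Reactants: 1 2,4-dihydroxybenzaldehyde; 2 prenyl bromide (1-bromo-3-methylbut-2-ene)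
Product: 3 2-hydroxy-4-[(3-methylbut-2-en-1-yl)oxy]benzaldehyde
Conditions: K2CO3 (1.0 equiv), acetone, rt
Reagents that add atoms: none
Why: Williamson ether synthesis; the 4-hydroxyl is the more acidic one and is not held in the hydrogen bond to the formyl group, so the mono-phenoxide should alkylate at O4 and leave the chelated 2-hydroxyl free.

**Step 2**
Reactants: 3 2-hydroxy-4-[(3-methylbut-2-en-1-yl)oxy]benzaldehyde
Product: 6 2,4-dihydroxy-5-(2-methylbut-3-en-2-yl)benzaldehyde, via 2-O-trimethylsilyl ether 4 (not isolated), via bis(trimethylsilyl) ether 5 (not isolated)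
Conditions: BSA (3 equiv), PhNEt2, 60 °C; then 185 °C (sealed tube); then MeOH, K2CO3 (cat.), 0 °C
Reagents that add atoms: none
Why: Aromatic Claisen rearrangement with silylation in the flask: N,O-bis(trimethylsilyl)acetamide (BSA) caps the hydrogen-bonded 2-hydroxyl as 4, which removes the chelate that would direct the [3,3] shift to C3, so the allyl unit should migrate with inversion to the less hindered C5, para to O2. The new phenol is silylated at once to 5, which blocks ring closure onto the new alkene, and methanolysis on work-up frees both hydroxyls.

**Step 3**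
Reactants: 6 2,4-dihydroxy-5-(2-methylbut-3-en-2-yl)benzaldehyde
Product: 7 2,4-bis[(tert-butoxycarbonyl)oxy]-5-(2-methylbut-3-en-2-yl)benzaldehyde
Conditions: Boc2O (2.4 equiv), DMAP (cat.), iPr2NEt, THF, 0 °C → rt
Reagents that add atoms: di-tert-butyl dicarbonate, CC(C)(C)OC(=O)OC(=O)OC(C)(C)C
Why: DMAP-catalysed O-acylation of both phenols to aryl tert-butyl carbonates; the acylpyridinium ion is reactive enough for the chelated 2-hydroxyl and for the 4-hydroxyl next to the quaternary carbon.

**Step 4**
Reactants: 7 2,4-bis[(tert-butoxycarbonyl)oxy]-5-(2-methylbut-3-en-2-yl)benzaldehyde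
Product: 8 2,4-bis[(tert-butoxycarbonyl)oxy]-5-(2-methylbut-3-en-2-yl)benzyl alcohol
Conditions: i-Bu2AlH (1.05 equiv), CH2Cl2, −78 °C; AcOH at −78 °C, then aq. potassium sodium tartrate
Reagents that add atoms: none
Why: Hydride reduction of an aldehyde; at −78 °C the aldehyde should react far faster than the hindered aryl carbonates and the alkene is inert. The aluminium alkoxide is protonated cold, before it can take over the neighbouring carbonate and start quinone methide formation.

**Step 5**
Reactants: 9 2-bromo-4,5-dimethoxybenzaldehyde
Product: 10 2-bromo-4,5-dihydroxybenzaldehyde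
Conditions: BBr3 (2.5 equiv), CH2Cl2, −78 °C → rt; H2O
Reagents that add atoms: none
Why: Lewis-acid cleavage of aryl methyl ethers; done first, while the molecule has no alkene or chromene that BBr3 could attack.

**Step 6**
Reactants: 10 2-bromo-4,5-dihydroxybenzaldehyde; 11 3-chloro-3-methylbut-1-yne
Product: 12 2-bromo-5-hydroxy-4-[(2-methylbut-3-yn-2-yl)oxy]benzaldehyde
Conditions: DBU (1.1 equiv), CuCl2·2H2O (1 mol%), MeCN, −5 → 0 °C, Ar
Reagents that add atoms: none
Why: Copper-catalysed etherification of a phenol with a tertiary propargylic chloride (through a copper acetylide); with one equivalent of base the anion sits on O4, para to the formyl group and the more acidic by far, so the ether should form there and leave the C5 hydroxyl free.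

**Step 7**
Reactants: 12 2-bromo-5-hydroxy-4-[(2-methylbut-3-yn-2-yl)oxy]benzaldehyde
Product: 13 2-bromo-5-[(tert-butyldimethylsilyl)oxy]-4-[(2-methylbut-3-yn-2-yl)oxy]benzaldehyde
Conditions: TBSCl, imidazole, DMF, 0 °C → rt
Reagents that add atoms: tert-butyldimethylsilyl chloride, CC(C)(C)[Si](C)(C)Cl
Why: Silylation of the remaining phenol; an aryl silyl ether should tolerate heat, palladium, the ylide and the Grignard base, and it is removed at the end without acid.

**Step 8**
Reactants: 13 2-bromo-5-[(tert-butyldimethylsilyl)oxy]-4-[(2-methylbut-3-yn-2-yl)oxy]benzaldehyde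
Product: 15 5-bromo-8-[(tert-butyldimethylsilyl)oxy]-2,2-dimethyl-2H-chromene-6-carbaldehyde, via allenyl phenol 14 (not isolated)
Conditions: PhNEt2, 170 °C
Reagents that add atoms: none
Why: Propargyl Claisen rearrangement to the only free ortho carbon (C3, between the ether oxygen and bromine) gives 14 after enolisation; a 1,5-hydrogen shift and 6π oxa-electrocyclisation then close the 2,2-dimethylpyran ring. The other ortho position carries the silyloxy group, so there is no regiochemical choice.

**Step 9**
Reactants: 15 5-bromo-8-[(tert-butyldimethylsilyl)oxy]-2,2-dimethyl-2H-chromene-6-carbaldehyde; 16 tributyl(3-methylbut-2-en-1-yl)stannane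
Product: 17 8-[(tert-butyldimethylsilyl)oxy]-2,2-dimethyl-5-(3-methylbut-2-en-1-yl)-2H-chromene-6-carbaldehyde
Conditions: Pd(PPh3)4 (5 mol%), DMF, 95 °C
Reagents that add atoms: none
Why: Stille coupling; the ortho formyl group speeds oxidative addition of zerovalent palladium into the hindered C–Br bond, and reductive elimination from the less crowded primary allyl–palladium form should give the linear prenyl arene. No fluoride is used, so the silyl ether stays.

**Step 10**
Reactants: 17 8-[(tert-butyldimethylsilyl)oxy]-2,2-dimethyl-5-(3-methylbut-2-en-1-yl)-2H-chromene-6-carbaldehyde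
Product: 18 tert-butyl{[2,2-dimethyl-5-(3-methylbut-2-en-1-yl)-6-vinyl-2H-chromen-8-yl]oxy}dimethylsilane
Conditions: Ph3PCH3Br, NaN(SiMe3)2, THF, 0 °C → rt
Reagents that add atoms: methyltriphenylphosphonium bromide, C[P+](c1ccccc1)(c1ccccc1)c1ccccc1.[Br-]
Why: Wittig methylenation of an aromatic aldehyde; the non-stabilised ylide reacts at 0 °C, and an amide base in slight deficit leaves the aryl silyl ether alone.

**Step 11**
Reactants: 8 2,4-bis[(tert-butoxycarbonyl)oxy]-5-(2-methylbut-3-en-2-yl)benzyl alcohol; 18 tert-butyl{[2,2-dimethyl-5-(3-methylbut-2-en-1-yl)-6-vinyl-2H-chromen-8-yl]oxy}dimethylsilane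
Product: 21 racemic tert-butyl 2-{8-[(tert-butyldimethylsilyl)oxy]-2,2-dimethyl-5-(3-methylbut-2-en-1-yl)-2H-chromen-6-yl}-6-(2-methylbut-3-en-2-yl)chroman-7-yl carbonate, via benzylic carbonate 19 (not isolated), via ortho-quinone methide 20 (not isolated)
Conditions: t-BuMgCl (1.0 equiv per 8), Et2O/PhMe, −78 °C → rt; 8 (2 equiv) in two portions
Reagents that add atoms: none
Why: t-BuMgCl deprotonates 8 at −78 °C without adding to the carbonates; on warming, the magnesium alkoxide takes the neighbouring tert-butoxycarbonyl group through a six-membered transition state to give the phenoxide of 19, which expels tert-butyl carbonate (lost as CO2 and tert-butoxide) and forms 20. 20 is an electron-poor 1-oxadiene, made more electrophilic by magnesium and by the remaining carbonate, and it should add the vinyl group of 18 in an inverse-electron-demand hetero-Diels–Alder reaction, the known way from ortho-quinone methides and styrenes to 2-arylchromans. The dihydropyran ring closes by [4+2] cycloaddition: the methide carbon bonds to the terminal CH2 of the vinyl group (chain C1–C2) and the carbonyl oxygen to the benzylic carbon (O–C3). The transition state is polarised, with positive charge building at the benzylic carbon, where the para pyran oxygen of ring B stabilises it, so only the 2-aryl regioisomer is expected. The one new stereocentre, C2, has no controlling element and forms as a racemate, which is harmless because step 12 turns it into a CH2 group. The step needs chemoselectivity among the three alkenes of 18 and the terminal alkene on 20: the aryl-conjugated, monosubstituted vinyl group is the most nucleophilic and least hindered, while the chromene double bond is shielded at C3 by the gem-dimethyl group, the prenyl alkene is trisubstituted and not conjugated, and the terminal alkene on 20 is unactivated. Since 20 also reacts with itself, 18 is the limiting partner and 8 is supplied in excess in two portions. One equivalent of base per 8 leaves no Grignard reagent to add to 20.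

**Step 12**
Reactants: 21 racemic tert-butyl 2-{8-[(tert-butyldimethylsilyl)oxy]-2,2-dimethyl-5-(3-methylbut-2-en-1-yl)-2H-chromen-6-yl}-6-(2-methylbut-3-en-2-yl)chroman-7-yl carbonate
Product: 22 tert-butyl 4-(3-{8-[(tert-butyldimethylsilyl)oxy]-2,2-dimethyl-5-(3-methylbut-2-en-1-yl)-2H-chromen-6-yl}propyl)-5-hydroxy-2-(2-methylbut-3-en-2-yl)phenyl carbonate
Conditions: Et3SiH (15 equiv), BF3·OEt2 (2 equiv), 2,6-di-tert-butyl-4-methylpyridine (0.3 equiv), CH2Cl2, −78 → −30 °C; aq. NaHCO3
Reagents that add atoms: none
Why: Ionic hydrogenolysis of a benzylic ether: BF3 on the chroman oxygen lets the O–C2 bond ionise to a cation stabilised by the para pyran oxygen of ring B, and the large excess of silane should deliver hydride before the neighbouring prenyl alkene can attack. The hindered pyridine removes stray protons that would attack the alkenes, the carbonate keeps ring A electron-poor, and the ring A carbon that could close an indane is meta to both oxygens.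

**Step 13**
Reactants: 22 tert-butyl 4-(3-{8-[(tert-butyldimethylsilyl)oxy]-2,2-dimethyl-5-(3-methylbut-2-en-1-yl)-2H-chromen-6-yl}propyl)-5-hydroxy-2-(2-methylbut-3-en-2-yl)phenyl carbonate
Product: 24 kazinol K, 4-{3-[8-hydroxy-2,2-dimethyl-5-(3-methylbut-2-en-1-yl)-2H-chromen-6-yl]propyl}-6-(2-methylbut-3-en-2-yl)benzene-1,3-diol, via desilylated carbonate 23 (not isolated)
Conditions: Bu4NF (1.5 equiv), THF, 0 °C; then K2CO3, MeOH, rt (degassed); aq. NH4Cl
Reagents that add atoms: none
Why: Fluoride desilylation of the aryl silyl ether, then base-mediated methanolysis (transesterification) of the aryl tert-butyl carbonate, with the phenoxide as leaving group. No acid is used, so the chromene, the prenyl group and the ortho-allyl phenol should survive; the route sets no stereocentre that could be lost.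

## Compound list

1 | 2,4-dihydroxybenzaldehyde | O=Cc1ccc(O)cc1O | starting material
2 | prenyl bromide (1-bromo-3-methylbut-2-ene) | CC(C)=CCBr | starting material
3 | 2-hydroxy-4-[(3-methylbut-2-en-1-yl)oxy]benzaldehyde | O=Cc1ccc(OCC=C(C)C)cc1O | intermediate
4 | 4-[(3-methylbut-2-en-1-yl)oxy]-2-[(trimethylsilyl)oxy]benzaldehyde | O=Cc1ccc(OCC=C(C)C)cc1O[Si](C)(C)C | intermediate (not isolated)
5 | 5-(2-methylbut-3-en-2-yl)-2,4-bis[(trimethylsilyl)oxy]benzaldehyde | O=Cc1cc(C(C)(C)C=C)c(O[Si](C)(C)C)cc1O[Si](C)(C)C | intermediate (not isolated)
6 | 2,4-dihydroxy-5-(2-methylbut-3-en-2-yl)benzaldehyde | O=Cc1cc(C(C)(C)C=C)c(O)cc1O | intermediate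
7 | 2,4-bis[(tert-butoxycarbonyl)oxy]-5-(2-methylbut-3-en-2-yl)benzaldehyde | O=Cc1cc(C(C)(C)C=C)c(OC(=O)OC(C)(C)C)cc1OC(=O)OC(C)(C)C | intermediate
8 | 2,4-bis[(tert-butoxycarbonyl)oxy]-5-(2-methylbut-3-en-2-yl)benzyl alcohol | OCc1cc(C(C)(C)C=C)c(OC(=O)OC(C)(C)C)cc1OC(=O)OC(C)(C)C | intermediate
9 | 2-bromo-4,5-dimethoxybenzaldehyde | COc1cc(Br)c(C=O)cc1OC | starting material
10 | 2-bromo-4,5-dihydroxybenzaldehyde | O=Cc1cc(O)c(O)cc1Br | intermediate
11 | 3-chloro-3-methylbut-1-yne | C#CC(C)(C)Cl | starting material
12 | 2-bromo-5-hydroxy-4-[(2-methylbut-3-yn-2-yl)oxy]benzaldehyde | O=Cc1cc(O)c(OC(C)(C)C#C)cc1Br | intermediate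
13 | 2-bromo-5-[(tert-butyldimethylsilyl)oxy]-4-[(2-methylbut-3-yn-2-yl)oxy]benzaldehyde | O=Cc1cc(O[Si](C)(C)C(C)(C)C)c(OC(C)(C)C#C)cc1Br | intermediate
14 | 2-bromo-5-[(tert-butyldimethylsilyl)oxy]-4-hydroxy-3-(3-methylbuta-1,2-dien-1-yl)benzaldehyde | O=Cc1cc(O[Si](C)(C)C(C)(C)C)c(O)c(C=C=C(C)C)c1Br | intermediate (not isolated)
15 | 5-bromo-8-[(tert-butyldimethylsilyl)oxy]-2,2-dimethyl-2H-chromene-6-carbaldehyde | O=Cc1cc(O[Si](C)(C)C(C)(C)C)c2OC(C)(C)C=Cc2c1Br | intermediate
16 | tributyl(3-methylbut-2-en-1-yl)stannane | CCCC[Sn](CCCC)(CCCC)CC=C(C)C | starting material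
17 | 8-[(tert-butyldimethylsilyl)oxy]-2,2-dimethyl-5-(3-methylbut-2-en-1-yl)-2H-chromene-6-carbaldehyde | O=Cc1cc(O[Si](C)(C)C(C)(C)C)c2OC(C)(C)C=Cc2c1CC=C(C)C | intermediate
18 | tert-butyl{[2,2-dimethyl-5-(3-methylbut-2-en-1-yl)-6-vinyl-2H-chromen-8-yl]oxy}dimethylsilane | C=Cc1cc(O[Si](C)(C)C(C)(C)C)c2OC(C)(C)C=Cc2c1CC=C(C)C | intermediate
19 | tert-butyl 4-[(tert-butoxycarbonyl)oxy]-2-hydroxy-5-(2-methylbut-3-en-2-yl)benzyl carbonate (present as its magnesium phenoxide) | CC(C)(C)OC(=O)OCc1cc(C(C)(C)C=C)c(OC(=O)OC(C)(C)C)cc1O | intermediate (not isolated)
20 | tert-butyl 6-(2-methylbut-3-en-2-yl)-4-methylidene-3-oxocyclohexa-1,5-dien-1-yl carbonate (ortho-quinone methide) | C=C1C=C(C(C)(C)C=C)C(OC(=O)OC(C)(C)C)=CC1=O | intermediate (not isolated)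
21 | racemic tert-butyl 2-{8-[(tert-butyldimethylsilyl)oxy]-2,2-dimethyl-5-(3-methylbut-2-en-1-yl)-2H-chromen-6-yl}-6-(2-methylbut-3-en-2-yl)chroman-7-yl carbonate | C=CC(C)(C)c1cc2CCC(c3cc(O[Si](C)(C)C(C)(C)C)c4OC(C)(C)C=Cc4c3CC=C(C)C)Oc2cc1OC(=O)OC(C)(C)C | intermediate
22 | tert-butyl 4-(3-{8-[(tert-butyldimethylsilyl)oxy]-2,2-dimethyl-5-(3-methylbut-2-en-1-yl)-2H-chromen-6-yl}propyl)-5-hydroxy-2-(2-methylbut-3-en-2-yl)phenyl carbonate | C=CC(C)(C)c1cc(CCCc2cc(O[Si](C)(C)C(C)(C)C)c3OC(C)(C)C=Cc3c2CC=C(C)C)c(O)cc1OC(=O)OC(C)(C)C | intermediate
23 | tert-butyl 5-hydroxy-4-{3-[8-hydroxy-2,2-dimethyl-5-(3-methylbut-2-en-1-yl)-2H-chromen-6-yl]propyl}-2-(2-methylbut-3-en-2-yl)phenyl carbonate | C=CC(C)(C)c1cc(CCCc2cc(O)c3OC(C)(C)C=Cc3c2CC=C(C)C)c(O)cc1OC(=O)OC(C)(C)C | intermediate (not isolated)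
24 | kazinol K, 4-{3-[8-hydroxy-2,2-dimethyl-5-(3-methylbut-2-en-1-yl)-2H-chromen-6-yl]propyl}-6-(2-methylbut-3-en-2-yl)benzene-1,3-diol (no stereocentre) | C=CC(C)(C)c1cc(CCCc2cc(O)c3c(c2CC=C(C)C)C=CC(C)(C)O3)c(O)cc1O | target

## Step count and weak points

Total: 13 steps. Longest linear sequence: 9 steps (steps 5 to 13, from 9); the ring A branch (steps 1 to 4) joins at step 11.

**Step 11 (key step).** The most likely failure is self-condensation of the quinone methide running faster than the cycloaddition, because the vinyl group of 18 is flanked by the prenyl group and is partly twisted out of conjugation. Capture of 20 by one of the other alkenes is a lesser risk.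

The fallback sets out from 18 and 8 and comes back at 22, leaving out 21. Hydroboration of the vinyl group of 18 with 9-BBN (selective for the monosubstituted alkene) and oxidation with NaBO3·4H2O would give 2-{8-[(tert-butyldimethylsilyl)oxy]-2,2-dimethyl-5-(3-methylbut-2-en-1-yl)-2H-chromen-6-yl}ethanol F1. CBr4/PPh3 would turn it into {[6-(2-bromoethyl)-2,2-dimethyl-5-(3-methylbut-2-en-1-yl)-2H-chromen-8-yl]oxy}(tert-butyl)dimethylsilane F2, and magnesium in THF into the Grignard reagent (2-{8-[(tert-butyldimethylsilyl)oxy]-2,2-dimethyl-5-(3-methylbut-2-en-1-yl)-2H-chromen-6-yl}ethyl)magnesium bromide F3. 8 is then deprotonated with t-BuMgCl at −78 °C in the presence of F3 and warmed. 20 forms as before and is intercepted by 1,4-addition of the carbanion, a known reaction of such quinone methides with Grignard reagents, to give 22 after aqueous work-up. The chain C1–C2 bond is then made by a far stronger nucleophile, and no benzylic C–O bond needs to be cut.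

**Step 12.** The most likely failure is capture of the benzylic cation by the neighbouring prenyl alkene (ring closure to an indane), or ionisation and reduction of the chromene ring, before the silane delivers hydride.

The fallback sets out from 15 and comes back at 22. Wittig methylenation of 15 would give [(5-bromo-2,2-dimethyl-6-vinyl-2H-chromen-8-yl)oxy](tert-butyl)dimethylsilane F4. Cycloaddition with 20 (from 8, as in step 11) would give racemic tert-butyl 2-{5-bromo-8-[(tert-butyldimethylsilyl)oxy]-2,2-dimethyl-2H-chromen-6-yl}-6-(2-methylbut-3-en-2-yl)chroman-7-yl carbonate F5. Et3SiH/BF3·OEt2 would open it to tert-butyl 4-(3-{5-bromo-8-[(tert-butyldimethylsilyl)oxy]-2,2-dimethyl-2H-chromen-6-yl}propyl)-5-hydroxy-2-(2-methylbut-3-en-2-yl)phenyl carbonate F6, now with no alkene beside the cation. A Stille coupling of F6 with 16 (Pd(PPh3)4, CuI, DMF, 100 °C) then puts in the prenyl group and gives 22.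

**Step 2.** The most likely failure is incomplete silylation of the hydrogen-bonded hydroxyl, which would send part of the [3,3] shift to C3; thermal follow-up reactions of the product at 185 °C are the second risk.

The fallback sets out from 1 and comes back at 6, and fixes the position with a halogen. Bromination of 1 (Br2, AcOH) at C5, the position para to O2 and ortho to O4, would give 5-bromo-2,4-dihydroxybenzaldehyde F7. A Suzuki–Miyaura coupling of F7 with 3,3-dimethylallylboronic acid pinacol ester (Pd(OAc)2, a bulky dialkylbiarylphosphine, K3PO4, aqueous THF) transfers the allyl unit through its γ-carbon and should give 6 directly.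

**Step 6.** The most likely failure is etherification at the C5 hydroxyl or at both hydroxyls.

The fallback sets out from 10 and comes back at 13, leaving out 12 and step 7. Silylation of both hydroxyls (TBSCl, imidazole) would give 2-bromo-4,5-bis[(tert-butyldimethylsilyl)oxy]benzaldehyde F8. K2CO3 in MeOH at 0 °C should cleave only the silyl ether para to the formyl group, which has the better phenoxide leaving group, and give 2-bromo-5-[(tert-butyldimethylsilyl)oxy]-4-hydroxybenzaldehyde F9. Copper-catalysed etherification of F9 with 11 then gives 13.

**Step 9.** The most likely failure is transfer of the prenyl group through its tertiary carbon, or slow coupling at the doubly flanked bromide with loss of bromine instead.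

The fallback sets out from 15 and comes back at 17. A Stille coupling with allyltributylstannane, which has no regiochemical choice, would give 5-allyl-8-[(tert-butyldimethylsilyl)oxy]-2,2-dimethyl-2H-chromene-6-carbaldehyde F10. Cross-metathesis of F10 with 2-methylbut-2-ene (second-generation Grubbs catalyst, CH2Cl2, 40 °C) then builds the trisubstituted alkene and gives 17.

## Further compounds

F1 | step 11 | 2-{8-[(tert-butyldimethylsilyl)oxy]-2,2-dimethyl-5-(3-methylbut-2-en-1-yl)-2H-chromen-6-yl}ethanol | OCCc1cc(O[Si](C)(C)C(C)(C)C)c2OC(C)(C)C=Cc2c1CC=C(C)C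
F2 | step 11 | {[6-(2-bromoethyl)-2,2-dimethyl-5-(3-methylbut-2-en-1-yl)-2H-chromen-8-yl]oxy}(tert-butyl)dimethylsilane | BrCCc1cc(O[Si](C)(C)C(C)(C)C)c2OC(C)(C)C=Cc2c1CC=C(C)C
F3 | step 11 | (2-{8-[(tert-butyldimethylsilyl)oxy]-2,2-dimethyl-5-(3-methylbut-2-en-1-yl)-2H-chromen-6-yl}ethyl)magnesium bromide | Br[Mg]CCc1cc(O[Si](C)(C)C(C)(C)C)c2OC(C)(C)C=Cc2c1CC=C(C)C
F4 | step 12 | [(5-bromo-2,2-dimethyl-6-vinyl-2H-chromen-8-yl)oxy](tert-butyl)dimethylsilane | C=Cc1cc(O[Si](C)(C)C(C)(C)C)c2OC(C)(C)C=Cc2c1Br
F5 | step 12 | racemic tert-butyl 2-{5-bromo-8-[(tert-butyldimethylsilyl)oxy]-2,2-dimethyl-2H-chromen-6-yl}-6-(2-methylbut-3-en-2-yl)chroman-7-yl carbonate | C=CC(C)(C)c1cc2CCC(c3cc(O[Si](C)(C)C(C)(C)C)c4OC(C)(C)C=Cc4c3Br)Oc2cc1OC(=O)OC(C)(C)C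
F6 | step 12 | tert-butyl 4-(3-{5-bromo-8-[(tert-butyldimethylsilyl)oxy]-2,2-dimethyl-2H-chromen-6-yl}propyl)-5-hydroxy-2-(2-methylbut-3-en-2-yl)phenyl carbonate | C=CC(C)(C)c1cc(CCCc2cc(O[Si](C)(C)C(C)(C)C)c3OC(C)(C)C=Cc3c2Br)c(O)cc1OC(=O)OC(C)(C)C
F7 | step 2 | 5-bromo-2,4-dihydroxybenzaldehyde | O=Cc1cc(Br)c(O)cc1O
F8 | step 6 | 2-bromo-4,5-bis[(tert-butyldimethylsilyl)oxy]benzaldehyde | O=Cc1cc(O[Si](C)(C)C(C)(C)C)c(O[Si](C)(C)C(C)(C)C)cc1Br
F9 | step 6 | 2-bromo-5-[(tert-butyldimethylsilyl)oxy]-4-hydroxybenzaldehyde | O=Cc1cc(O[Si](C)(C)C(C)(C)C)c(O)cc1Br
F10 | step 9 | 5-allyl-8-[(tert-butyldimethylsilyl)oxy]-2,2-dimethyl-2H-chromene-6-carbaldehyde | O=Cc1cc(O[Si](C)(C)C(C)(C)C)c2OC(C)(C)C=Cc2c1CC=C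
A1 | alternative 1 | 5-{3-[2,4-bis(methoxymethoxy)-5-(2-methylbut-3-en-2-yl)phenyl]propyl}-3,4-bis(3-methylbut-2-en-1-yl)benzene-1,2-diol | C=CC(C)(C)c1cc(CCCc2cc(O)c(O)c(CC=C(C)C)c2CC=C(C)C)c(OCOC)cc1OCOC
A2 | alternative 1 | (3,4-diacetoxy-6-{3-[2,4-bis(methoxymethoxy)-5-(2-methylbut-3-en-2-yl)phenyl]propyl}-1,2-phenylene)bis(methylene) bis(2,2-dimethylpropanoate) | C=CC(C)(C)c1cc(CCCc2cc(OC(C)=O)c(OC(C)=O)c(COC(=O)C(C)(C)C)c2COC(=O)C(C)(C)C)c(OCOC)cc1OCOC
A3 | alternative 1 | 2-methylprop-1-en-1-ylmagnesium bromide | CC(C)=C[Mg]Br
A4 | alternative 2 | 2,2-dimethyl-5-(3-methylbut-2-en-1-yl)-6-[(triisopropylsilyl)oxy]chroman-8-ol | CC1(C)CCc2c(CC=C(C)C)c(O[Si](C(C)C)(C(C)C)C(C)C)cc(O)c2O1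
A5 | alternative 2 | 2-diazo-1-(2,2-dimethyl-3,4-dihydro-2H-pyran-5-yl)-5-methylhex-4-en-1-one | CC(C)=CCC(=[N+]=[N-])C(=O)C1=COC(C)(C)CC1
A6 | alternative 2 | (triisopropylsilyloxy)acetylene | C#CO[Si](C(C)C)(C(C)C)C(C)C
A7 | alternative 3 | 4-(2-methylbut-3-en-2-yl)-6-{3-[8-(methoxymethoxy)-2,2-dimethyl-5-(3-methylbut-2-en-1-yl)-2H-chromen-6-yl]propyl}cyclohexane-1,3-dione (mixture of diastereomers) | O=C1CC(=O)C(C(C)(C)C=C)CC1CCCc1cc(OCOC)c2OC(C)(C)C=Cc2c1CC=C(C)C
A8 | alternative 3 | 6-[8-(methoxymethoxy)-2,2-dimethyl-5-(3-methylbut-2-en-1-yl)-2H-chromen-6-yl]hexan-2-one | CC(=O)CCCCc1cc(OCOC)c2OC(C)(C)C=Cc2c1CC=C(C)C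
A9 | alternative 3 | methyl 3,3-dimethyl-2-methylidenepent-4-enoate | C=CC(C)(C)C(=C)C(=O)OC
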